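**Plan**

- Retrosynthesis: the four phenols are masked as MOM ethers. The C3–OH is cut (enolate hydroxylation) and C4=O is taken back to a carbinol. The aryl ether bond O1–C8a of the pyranone ring is then cut to an open 1,3-diol with Br on C8a. The diol comes from a chalcone epoxide, and the chalcone from C2–C3 (aldol condensation) of a ring-A bromoacetophenone and a ring-B geranyl benzaldehyde.
- Forward: ring-B aldehyde (aryl–geranyl bond by arylcopper allylation) and ring-A ketone (acetyl by Nencki acylation) → chalcone → epoxide → 1,3-diol → ring C by O1–C8a closure → C4 ketone → C3–OH → free phenols. Rings A and B are bought; ring C is the only ring made.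
- Enabling feature: C8a of ring A carries Br ortho to the C4 side chain, and the C2 carbinol oxygen is the only hydroxyl that can reach it through a six-membered array (O–C2–C3–C4–C4a–C8a). The C4–OH could only give a four-membered benzoxete. Holding C4 as CH–OH during closure removes the β-hydroxy ketone that would otherwise undergo retro-aldol or E1cB under base.
- Stereochemistry: C2 comes from the Juliá–Colonna epoxidation (its Cβ–O bond is never broken afterwards). C3 comes from hydroxylation of the flavanone enolate anti to the C2 aryl group (2,3-trans). C4 epimers converge on oxidation.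

Key step: step 9

Remark: flavonoid numbering (O1, C2, C3, C4, C4a, C8a) is used also for open-chain precursors; C4 is carried as a mixture of carbinol epimers from step 8 to step 10 and is therefore written without configuration; "geranyl" means (2E)-3,7-dimethylocta-2,6-dien-1-yl and "MOM" means methoxymethyl.

**Route**

Step 1
Reactants: 1 3-bromo-4,5-dihydroxybenzaldehyde
Product: 2 3-bromo-4,5-bis(methoxymethoxy)benzaldehyde
Conditions: MOMCl, iPr2NEt, CH2Cl2, 0 °C to rt
Reagents that add atoms: chloromethyl methyl ether COCCl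
Why: Double O-alkylation of the catechol with MOMCl under Hünig's base (MOM ether formation) masks both phenols as base-stable acetals that also assist the later bromine–lithium exchange.

Step 2
Reactants: 2 3-bromo-4,5-bis(methoxymethoxy)benzaldehyde
Product: 3 1-bromo-5-(dimethoxymethyl)-2,3-bis(methoxymethoxy)benzene
Conditions: HC(OMe)3, MeOH, PPTS (cat.), rt; Et3N quench
Reagents that add atoms: trimethyl orthoformate COC(OC)OC
Why: Acid-catalysed acetalisation with trimethyl orthoformate as dehydrating agent masks the aldehyde against n-BuLi, and PPTS at room temperature is too weak to cleave the aryl MOM ethers.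

Step 3
Reactants: 3 1-bromo-5-(dimethoxymethyl)-2,3-bis(methoxymethoxy)benzene; 4 geranyl bromide
Product: 8 3-geranyl-4,5-bis(methoxymethoxy)benzaldehyde, via aryllithium 5 (not isolated), via arylcopper 6 (not isolated), via geranylated dimethyl acetal 7 (not isolated)
Conditions: n-BuLi, THF, −78 °C; CuBr·SMe2, −78 to −40 °C; 4, −78 °C to rt; then 1 M aq. HCl, THF, 0 °C
Reagents that add atoms: water O
Why: Bromine–lithium exchange, transmetalation to the arylcopper and SN2 allylation at the primary carbon of geranyl bromide (copper-mediated aryl–allyl coupling) should install the side chain with the E-alkene unchanged, and the dilute acid of the work-up hydrolyses the dimethyl acetal far faster than the aryl MOM ethers.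

Step 4
Reactants: 9 5-bromoresorcinol
Product: 10 1-(2-bromo-4,6-dihydroxyphenyl)ethanone
Conditions: AcOH, ZnCl2, 140 °C
Reagents that add atoms: acetic acid CC(=O)O
Why: Nencki (Friedel–Crafts) acylation of the resorcinol goes para to one hydroxyl and ortho to the other, i.e. at C4 next to bromine rather than between the two hydroxyls, as in the conversion of orcinol into orcacetophenone.

Step 5
Reactants: 10 1-(2-bromo-4,6-dihydroxyphenyl)ethanone
Product: 11 1-[2-bromo-4,6-bis(methoxymethoxy)phenyl]ethanone
Conditions: NaH, MOMCl, DMF, 0 °C to rt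
Reagents that add atoms: chloromethyl methyl ether COCCl
Why: Williamson-type MOM protection via the sodium phenoxides, NaH being needed for the hydroxyl that is hydrogen-bonded to the ketone.

Step 6
Reactants: 8 3-geranyl-4,5-bis(methoxymethoxy)benzaldehyde; 11 1-[2-bromo-4,6-bis(methoxymethoxy)phenyl]ethanone
Product: 12 (2E)-1-[2-bromo-4,6-bis(methoxymethoxy)phenyl]-3-[3-geranyl-4,5-bis(methoxymethoxy)phenyl]prop-2-en-1-one
Conditions: KOH, EtOH, rt
Reagents that add atoms: none
Why: Claisen–Schmidt aldol condensation of the methyl ketone enolate with the non-enolisable aldehyde, the E-enone arising from E1cB dehydration under thermodynamic control.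

Step 7
Reactants: 12 (2E)-chalcone
Product: 13 [2-bromo-4,6-bis(methoxymethoxy)phenyl][(2S,3R)-3-[3-geranyl-4,5-bis(methoxymethoxy)phenyl]oxiran-2-yl]methanone
Conditions: poly-D-leucine, urea–H2O2, DBU, THF, rt
Reagents that add atoms: hydrogen peroxide (used as its urea adduct) OO
Why: Juliá–Colonna epoxidation (Weitz–Scheffer addition of hydroperoxide inside the poly-leucine helix) attacks only the electron-poor enone, so the two geranyl alkenes are untouched, and the D-polymer is chosen because the L-polymer gives the (2R,3S) series, the trans geometry following from the E-enone.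

Step 8
Reactants: 13 (2S,3R)-epoxy ketone
Product: 15 (3S)-1-[2-bromo-4,6-bis(methoxymethoxy)phenyl]-3-[3-geranyl-4,5-bis(methoxymethoxy)phenyl]propane-1,3-diol, via epoxy alcohol 14 (not isolated)
Conditions: Red-Al, THF, −20 to 0 °C; aq. Rochelle salt
Reagents that add atoms: none
Why: Red-Al first reduces the ketone and the resulting C4 alkoxyaluminate then delivers hydride intramolecularly to the adjacent epoxide carbon (the known 1,3-diol-selective reductive opening of 3-aryl-2,3-epoxy alcohols), so the benzylic C–O bond survives with its configuration as the (S)-C2 carbinol.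

Step 9
Reactants: 15 (3S)-1,3-diol
Product: 16 (2S)-2-[3-geranyl-4,5-bis(methoxymethoxy)phenyl]-5,7-bis(methoxymethoxy)chroman-4-ol
Conditions: CuI (10 mol %), 3,4,7,8-tetramethyl-1,10-phenanthroline (20 mol %), Cs2CO3, toluene (degassed), 110 °C
Reagents that add atoms: none
Why: Ullmann-type copper(I)-catalysed intramolecular O-arylation: the C2 alkoxide bound to the phenanthroline–copper(I) centre undergoes oxidative addition into the C8a–Br bond of ring A and C–O reductive elimination forms O1–C8a. The closest known reaction type is the copper- or palladium-catalysed cyclisation of 1-aryl-3-(2-bromoaryl)propan-1-ols to 2-arylchromans (flavans). The pyran ring (O1, C2, C3, C4, C4a, C8a) closes in a 6-exo mode onto the aromatic carbon. No stereocentre is created: C2 keeps the configuration set in step 7 because only its O–H bond is broken, and C4 is a mixture that is erased in step 10. The step needs chemoselection between the two benzylic hydroxyls and freedom from base-induced aldol chemistry. The substrate secures both, since the C4–OH could only form a four-membered benzoxete and so remains a spectator, and with C4 at the carbinol level there is no β-hydroxy ketone that could undergo retro-aldol or E1cB loss of water to the chalcone and thereby erase C2.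

Step 10
Reactants: 16 (2S)-flavan-4-ol
Product: 17 (2S)-2-[3-geranyl-4,5-bis(methoxymethoxy)phenyl]-5,7-bis(methoxymethoxy)chroman-4-one
Conditions: Dess–Martin periodinane, CH2Cl2, rt
Reagents that add atoms: none
Why: Dess–Martin oxidation of the benzylic secondary alcohol to the chromanone under neutral conditions converges both C4 epimers and leaves the alkenes, MOM ethers and the C2 centre alone.

Step 11
Reactants: 17 (2S)-flavanone
Product: 19 (2R,3R)-2-[3-geranyl-4,5-bis(methoxymethoxy)phenyl]-3-hydroxy-5,7-bis(methoxymethoxy)chroman-4-one, via potassium enolate 18 (not isolated)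
Conditions: KHMDS, THF, −78 °C; 2-(phenylsulfonyl)-3-phenyloxaziridine, −78 °C; aq. NH4Cl at −78 °C
Reagents that add atoms: 2-(phenylsulfonyl)-3-phenyloxaziridine O=S(=O)(c1ccccc1)N1OC1c1ccccc1
Why: Davis enolate hydroxylation: the kinetic potassium enolate formed at C3 takes electrophilic oxygen from the oxaziridine on the face anti to the C2 aryl group, which sets the 2,3-trans (3R) centre, and this reagent does not epoxidise the isolated trisubstituted alkenes.

Step 12
Reactants: 19 (2R,3R)-tetra-MOM dihydroflavonol
Product: 20 (2R,3R)-2-[3-geranyl-4,5-dihydroxyphenyl]-3,5,7-trihydroxychroman-4-one (CNP0153097.1)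
Conditions: HCl (ca. 1 M), MeOH, 40 °C
Reagents that add atoms: none
Why: Acid-catalysed acetal exchange with methanol removes all four MOM ethers as dimethoxymethane under conditions mild enough for the geranyl chain and the trans-dihydroflavonol.

**Compound list**

1 | 3-bromo-4,5-dihydroxybenzaldehyde | O=Cc1cc(O)c(O)c(Br)c1 | starting material
2 | 3-bromo-4,5-bis(methoxymethoxy)benzaldehyde | O=Cc1cc(OCOC)c(OCOC)c(Br)c1 | intermediate
3 | 1-bromo-5-(dimethoxymethyl)-2,3-bis(methoxymethoxy)benzene | COC(OC)c1cc(OCOC)c(OCOC)c(Br)c1 | intermediate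
4 | geranyl bromide, (2E)-1-bromo-3,7-dimethylocta-2,6-diene | CC(C)=CCC/C(C)=C/CBr | starting material
5 | [5-(dimethoxymethyl)-2,3-bis(methoxymethoxy)phenyl]lithium | COC(OC)c1cc(OCOC)c(OCOC)c([Li])c1 | intermediate
6 | [5-(dimethoxymethyl)-2,3-bis(methoxymethoxy)phenyl]copper | COC(OC)c1cc(OCOC)c(OCOC)c([Cu])c1 | intermediate
7 | 5-(dimethoxymethyl)-1-geranyl-2,3-bis(methoxymethoxy)benzene | CC(C)=CCC/C(C)=C/Cc1cc(C(OC)OC)cc(OCOC)c1OCOC | intermediate
8 | 3-geranyl-4,5-bis(methoxymethoxy)benzaldehyde | CC(C)=CCC/C(C)=C/Cc1cc(C=O)cc(OCOC)c1OCOC | intermediate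
9 | 5-bromoresorcinol (5-bromobenzene-1,3-diol) | Oc1cc(O)cc(Br)c1 | starting material
10 | 1-(2-bromo-4,6-dihydroxyphenyl)ethanone | CC(=O)c1c(O)cc(O)cc1Br | intermediate
11 | 1-[2-bromo-4,6-bis(methoxymethoxy)phenyl]ethanone | CC(=O)c1c(OCOC)cc(OCOC)cc1Br | intermediate
12 | (2E)-1-[2-bromo-4,6-bis(methoxymethoxy)phenyl]-3-[3-geranyl-4,5-bis(methoxymethoxy)phenyl]prop-2-en-1-one | CC(C)=CCC/C(C)=C/Cc1cc(/C=C/C(=O)c2c(Br)cc(OCOC)cc2OCOC)cc(OCOC)c1OCOC | intermediate
13 | [2-bromo-4,6-bis(methoxymethoxy)phenyl][(2S,3R)-3-[3-geranyl-4,5-bis(methoxymethoxy)phenyl]oxiran-2-yl]methanone | CC(C)=CCC/C(C)=C/Cc1cc([C@H]2O[C@@H]2C(=O)c2c(Br)cc(OCOC)cc2OCOC)cc(OCOC)c1OCOC | intermediate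
14 | epoxy alcohol: ketone of 13 reduced, epoxide as in 13, C4 epimers (alkoxyaluminate in the flask) | CC(C)=CCC/C(C)=C/Cc1cc([C@H]2O[C@@H]2C(O)c2c(Br)cc(OCOC)cc2OCOC)cc(OCOC)c1OCOC | intermediate
15 | (3S)-1-[2-bromo-4,6-bis(methoxymethoxy)phenyl]-3-[3-geranyl-4,5-bis(methoxymethoxy)phenyl]propane-1,3-diol (C1 epimers) | CC(C)=CCC/C(C)=C/Cc1cc([C@@H](O)CC(O)c2c(Br)cc(OCOC)cc2OCOC)cc(OCOC)c1OCOC | intermediate
16 | (2S)-2-[3-geranyl-4,5-bis(methoxymethoxy)phenyl]-5,7-bis(methoxymethoxy)chroman-4-ol (C4 epimers) | CC(C)=CCC/C(C)=C/Cc1cc([C@H]2Oc3cc(OCOC)cc(OCOC)c3C(O)C2)cc(OCOC)c1OCOC | intermediate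
17 | (2S)-2-[3-geranyl-4,5-bis(methoxymethoxy)phenyl]-5,7-bis(methoxymethoxy)chroman-4-one | CC(C)=CCC/C(C)=C/Cc1cc([C@H]2Oc3cc(OCOC)cc(OCOC)c3C(=O)C2)cc(OCOC)c1OCOC | intermediate
18 | potassium enolate of 17 (C3=C4 enolate) | CC(C)=CCC/C(C)=C/Cc1cc([C@H]2Oc3cc(OCOC)cc(OCOC)c3C([O-])=C2)cc(OCOC)c1OCOC.[K+] | intermediate
19 | (2R,3R)-2-[3-geranyl-4,5-bis(methoxymethoxy)phenyl]-3-hydroxy-5,7-bis(methoxymethoxy)chroman-4-one | CC(C)=CCC/C(C)=C/Cc1cc([C@H]2Oc3cc(OCOC)cc(OCOC)c3C(=O)[C@@H]2O)cc(OCOC)c1OCOC | intermediate
20 | (2R,3R)-2-[3-[(2E)-3,7-dimethylocta-2,6-dien-1-yl]-4,5-dihydroxyphenyl]-3,5,7-trihydroxy-2,3-dihydro-4H-chromen-4-one | CC(C)=CCC/C(C)=C/Cc1cc([C@H]2Oc3cc(O)cc(O)c3C(=O)[C@@H]2O)cc(O)c1O | target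

**Step count and risks**

Total step count: 12. Longest linear sequence: 10 steps (1, 2, 3, 6, 7, 8, 9, 10, 11, 12).

Steps most likely to fail:

Step 11. The flavanone enolate may open by β-elimination of the ring aryloxide (retro-oxa-Michael), which would give chalcone and erode C2, or the oxidant may add with poor facial selectivity. The fallback takes the C3 oxygen from the epoxide before ring closure, so no enolate is needed. It sets out from 13: NaBH4 (MeOH, 0 °C) would give the epoxy alcohol 14, now isolated. Cs2CO3 under CO2 in DMF would let the C4 carbonate anion attack the neighbouring epoxide carbon in a 5-exo mode with inversion, giving the hydroxy carbonate F1, in which the C2–OH is free and anti to the C3 oxygen. Palladium-catalysed intramolecular etherification (Pd(OAc)2, 2-(di-tert-butylphosphino)-1,1'-binaphthyl, K3PO4, toluene, 65 °C) would close O1–C8a to the carbonate-bridged flavan F2. K2CO3 in MeOH would release the 2,3-trans-flavan-3,4-diol F3, and MnO2 in CH2Cl2 would oxidise only the benzylic C4 carbinol, rejoining the route at 19.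

Step 7. Hydroperoxide addition may be slow and poorly face-selective, because the di-ortho-substituted aryl ketone is twisted and fits the polypeptide helix badly. The fallback sets C2 by C–B instead of C–O bond formation and sets out from 12. Copper-catalysed asymmetric conjugate borylation (CuCl, NaOtBu, the Josiphos enantiomer that places boron on the face later occupied by oxygen, B2pin2, MeOH, THF) would give the β-boryl ketone F4. NaBH4 in MeOH would reduce the ketone to the β-boryl alcohol F5, and NaBO3·4H2O in THF/H2O would oxidise the C–B bond with retention, rejoining the route at 15.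

Step 9. Oxidative addition into the electron-rich, ortho-substituted aryl bromide may be slow, so that reductive debromination or copper-mediated oxidation of the benzylic carbinols competes. The fallback closes the ring at the ketone level with palladium under a weak base and sets out from 13. Reductive cleavage of the Cα–O bond with (PhSe)2/NaBH4/AcOH in EtOH would give the (3S)-β-hydroxy ketone F6. Palladium-catalysed intramolecular etherification (Pd(OAc)2, 2-(di-tert-butylphosphino)-1,1'-binaphthyl, K3PO4, toluene, 60 °C), in which the alkoxide is generated only on palladium, would then give 17 directly, by-passing 15 and 16.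

**Further compounds**

F1 | step 11 | hydroxy carbonate: cyclic C3/C4 carbonate with free C2–OH anti to the C3 oxygen (C4 epimers) | CC(C)=CCC/C(C)=C/Cc1cc([C@@H](O)[C@H]2OC(=O)OC2c2c(Br)cc(OCOC)cc2OCOC)cc(OCOC)c1OCOC
F2 | step 11 | carbonate-bridged flavan: 2,3-trans-flavan-3,4-diyl carbonate, tetra-MOM ether (C4 epimers) | CC(C)=CCC/C(C)=C/Cc1cc([C@H]2Oc3cc(OCOC)cc(OCOC)c3C3OC(=O)O[C@H]23)cc(OCOC)c1OCOC
F3 | step 11 | 2,3-trans-flavan-3,4-diol, tetra-MOM ether (C4 epimers) | CC(C)=CCC/C(C)=C/Cc1cc([C@H]2Oc3cc(OCOC)cc(OCOC)c3C(O)[C@@H]2O)cc(OCOC)c1OCOC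
F4 | step 7 | β-boryl ketone: 1-[2-bromo-4,6-bis(methoxymethoxy)phenyl]-3-[3-geranyl-4,5-bis(methoxymethoxy)phenyl]-3-(pinacolboryl)propan-1-one | CC(C)=CCC/C(C)=C/Cc1cc([C@@H](B2OC(C)(C)C(C)(C)O2)CC(=O)c2c(Br)cc(OCOC)cc2OCOC)cc(OCOC)c1OCOC
F5 | step 7 | β-boryl alcohol: ketone of F4 reduced (C1 epimers) | CC(C)=CCC/C(C)=C/Cc1cc([C@@H](B2OC(C)(C)C(C)(C)O2)CC(O)c2c(Br)cc(OCOC)cc2OCOC)cc(OCOC)c1OCOC
F6 | step 9 | (3S)-1-[2-bromo-4,6-bis(methoxymethoxy)phenyl]-3-[3-geranyl-4,5-bis(methoxymethoxy)phenyl]-3-hydroxypropan-1-one | CC(C)=CCC/C(C)=C/Cc1cc([C@@H](O)CC(=O)c2c(Br)cc(OCOC)cc2OCOC)cc(OCOC)c1OCOC
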